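## Retrosynthetic overview

1. Target ⇒ tricyclic allylic alcohol + diangeloyl peroxide: both ester C–O bonds (C8–O, C9–O) are made in one operation by syn-bis(acyloxylation) of the C8=C9 alkene, anti to the C7 hydroxyl.
2. Tricyclic allylic alcohol ⇒ bicyclic tosylhydrazone: the seven-membered ring is formed last, by C5–C6 radical closure of an isopropenyl carbinol onto the cyclobutanone hydrazone, with C5 ending as C–H.
3. Z-dienyl carbinol ⇒ bicyclic alkyne + methacrolein: C7–C8 bond by asymmetric alkynylation, then Z-semihydrogenation.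
4. Bicyclic enedione ⇒ acyclic acid: cyclobutane and six-membered ring are formed together, first, by intramolecular vinylketene–alkene [2+2]; a silyloxy relay stereocentre at C1 later becomes the enone carbonyl.
5. Acyclic acid ⇒ enynal + silyl dienolate: C1–C2 bond by enantioselective vinylogous Mukaiyama aldol reaction.

Assumption: the target is made exactly as drawn (both esters Z, i.e. angelates). Locants C1–C11 in the running text are longipinane locants (C1 ring ketone, C2=C3 enone, C4/C11 bridgeheads, C5/C10 one-carbon bridges, C6 gem-dimethyl carbon, C7–C9 oxygenated carbons); names of bicyclic intermediates use bicyclo[3.1.1]heptane locants. The catalyst antipodes in steps 3 and 9 are those that give the (S)-carbinols drawn.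

## Route

Step 1
Reactants: 1 (2E)-3-methylpent-2-en-4-yn-1-ol
Product: 2 (2E)-3-methylpent-2-en-4-ynal
Conditions: MnO2 (activated, 15 equiv), CH2Cl2, rt; filtered and used as a solution
Reagents that add atoms: none
Why: Allylic alcohol oxidation with activated MnO2 stops at the aldehyde, keeps the E-alkene geometry, leaves the terminal alkyne alone and creates no stereocentre.

Step 2
Reactants: 3 methyl 3-methylbut-2-enoate
Product: 4 tert-butyl[(1-methoxy-3-methylbuta-1,3-dien-1-yl)oxy]dimethylsilane (silyl dienolate, mixture of ketene-acetal isomers)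
Conditions: LiN(iPr)2, THF, −78 °C; then TBSCl, DMPU, −78 °C → rt
Reagents that add atoms: tert-butyl(chloro)dimethylsilane (TBSCl), CC(C)(C)[Si](C)(C)Cl
Why: Kinetic γ-deprotonation of the senecioate followed by O-silylation (silyl ketene acetal formation) gives the cross-conjugated silyl dienolate needed for a vinylogous Mukaiyama aldol reaction, with no stereocentre formed.

Step 3
Reactants: 2 (2E)-3-methylpent-2-en-4-ynal; 4 silyl dienolate
Product: 5 methyl (2E,5S,6E)-5-hydroxy-3,7-dimethylnona-2,6-dien-8-ynoate
Conditions: SiCl4 (1.1 equiv), Denmark-type binaphthyldiamine bisphosphoramide (2 mol %), iPr2NEt (10 mol %), CH2Cl2, −78 °C; aqueous work-up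
Reagents that add atoms: none
Why: Vinylogous Mukaiyama aldol reaction under Lewis-base activation of SiCl4, in which the chiral phosphoramide-bound silicon cation holds the enal so that the unhindered γ-carbon of 4 attacks one aldehyde face only, which sets the C5 carbinol as S, while the new enoate forms as the 2E isomer with its methyl group cis to the ester.

Step 4
Reactants: 5 methyl (2E,5S,6E)-5-hydroxy-3,7-dimethylnona-2,6-dien-8-ynoate
Product: 6 methyl (2E,5S,6E)-5-[(tert-butyldimethylsilyl)oxy]-3,7-dimethylnona-2,6-dien-8-ynoate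
Conditions: TBSOTf, 2,6-lutidine, CH2Cl2, −78 → 0 °C
Reagents that add atoms: tert-butyldimethylsilyl trifluoromethanesulfonate (TBSOTf), CC(C)(C)[Si](C)(C)OS(=O)(=O)C(F)(F)F
Why: Silyl ether formation with a silyl triflate and a hindered pyridine base protects the secondary carbinol without touching the stereocentre, the enoate or the alkyne.

Step 5
Reactants: 6 TBS-protected methyl ester
Product: 7 (2E,5S,6E)-5-[(tert-butyldimethylsilyl)oxy]-3,7-dimethylnona-2,6-dien-8-ynoic acid
Conditions: LiOH, THF/MeOH/H2O, 40 °C; then cold 1 M HCl to pH 3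
Reagents that add atoms: lithium hydroxide (hydroxide oxygen), [Li+].[OH-]
Why: Ester saponification gives the free acid needed for ketene generation, while the TBS ether, both alkene geometries and the C5 stereocentre are stable to aqueous hydroxide at 40 °C.

Step 6
Reactants: 7 (2E,5S,6E)-5-[(tert-butyldimethylsilyl)oxy]-3,7-dimethylnona-2,6-dien-8-ynoic acid
Product: 10 (1R,2S,5R,7R)-2-[(tert-butyldimethylsilyl)oxy]-7-ethynyl-7-methyl-4-methylidenebicyclo[3.1.1]heptan-6-one (ethynyl anti to the C2–C4 bridge; silyloxy trans to C7), via acid chloride 8 (not isolated), via vinylketene 9 (not isolated)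
Conditions: (COCl)2, DMF (cat.), CH2Cl2, 0 °C → rt, evaporate; then slow addition to Et3N (5 equiv), PhMe (0.01 M), 110 °C; chromatographic removal of the minor C2 epimer (which carries the antipodal ring system)
Reagents that add atoms: none
Why: Intramolecular vinylketene–alkene [2+2] cycloaddition (Snider-type crossed mode), in which Et3N removes a proton from the methyl group cis to the acyl chloride, the ketene carbonyl carbon bonds to the alkene CH and the ketene α-carbon to the carbon that carries methyl and ethynyl, the E-alkene geometry is transferred so that the methyl ends syn and the ethynyl anti to the three-carbon bridge, and the silyloxy stereocentre steers the ketene to the alkene face that leaves OTBS trans to the methyl-bearing bridge (avoiding a clash with that methyl), which fixes the absolute configuration of the three new ring stereocentres.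

Step 7
Reactants: 10 bicyclic silyloxy ketone
Product: 11 (1R,2S,5R,7R)-7-ethynyl-2-hydroxy-7-methyl-4-methylidenebicyclo[3.1.1]heptan-6-one
Conditions: HF·pyridine, pyridine, THF, 0 °C → rt
Reagents that add atoms: none
Why: Silyl ether cleavage with buffered HF·pyridine frees the C2 carbinol under conditions that neither epimerise nor fragment the β-hydroxy cyclobutanone, whose α-carbons are bridgeheads.

Step 8
Reactants: 11 bicyclic hydroxy ketone
Product: 13 (1R,5R,7R)-7-ethynyl-4,7-dimethylbicyclo[3.1.1]hept-3-ene-2,6-dione, via exocyclic-alkene dione 12 (not isolated)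
Conditions: (COCl)2, DMSO, CH2Cl2, −78 °C; Et3N, −78 °C → rt; then DBU (0.2 equiv), rt
Reagents that add atoms: none
Why: Swern oxidation gives the β,γ-unsaturated ketone 12 and base-mediated isomerisation through its dienolate moves the exocyclic alkene into conjugation (verbenone-type enone), which removes the relay stereocentre after it has done its work and cannot touch the three ring stereocentres because every remaining α-position is a bridgehead or quaternary.

Step 9
Reactants: 13 bicyclic enedione alkyne; 14 methacrolein (2-methylprop-2-enal, 3 equiv)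
Product: 15 (1R,5R,7R)-7-[(3S)-3-hydroxy-4-methylpent-4-en-1-yn-1-yl]-4,7-dimethylbicyclo[3.1.1]hept-3-ene-2,6-dione
Conditions: Me2Zn (3 equiv), (R,R)-ProPhenol (10 mol %), Ph3P=O (20 mol %), PhMe, 0 → 4 °C; aq. NH4Cl
Reagents that add atoms: none
Why: Zinc–ProPhenol catalysed asymmetric alkynylation, in which the dinuclear zinc alkynylide formed from the terminal alkyne and Me2Zn adds 1,2 to methacrolein under catalyst control (the ring stereocentres are too remote to interfere) to set the new carbinol as S, while alkynylzinc species do not add to the hindered ketones.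

Step 10
Reactants: 15 propargylic alcohol
Product: 16 (1R,5R,7R)-7-[(1Z,3R)-3-hydroxy-4-methylpenta-1,4-dien-1-yl]-4,7-dimethylbicyclo[3.1.1]hept-3-ene-2,6-dione
Conditions: H2 (1 atm), Pd/CaCO3 poisoned with Pb(OAc)2, quinoline, EtOAc, rt, stopped at 1 equiv H2
Reagents that add atoms: none
Why: Lindlar semihydrogenation adds H2 syn to the alkyne to give the Z-alkene that the later ring closure requires, and the poisoned catalyst spares the enone and the 1,1-disubstituted alkene (the carbinol descriptor changes from S to R only because the priorities change).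

Step 11
Reactants: 16 Z-dienyl carbinol dione
Product: 17 C6 mono(4-methylbenzenesulfonyl)hydrazone of 16 (cyclobutanone carbonyl; C=N geometry not defined)
Conditions: TsNHNH2 (1.05 equiv), MeOH, rt
Reagents that add atoms: 4-methylbenzenesulfonohydrazide (TsNHNH2), Cc1ccc(cc1)S(=O)(=O)NN
Why: Hydrazone condensation occurs selectively at the strained, non-conjugated cyclobutanone carbonyl, which is far more electrophilic than the conjugated enone carbonyl, under neutral conditions that do not cleave the β-diketone.

Step 12
Reactants: 17 cyclobutanone tosylhydrazone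
Product: 20 (7R)-7-hydroxylongipina-2,8-dien-1-one (7-OH on the face of the seven-membered ring that carries C4), via cyclised sulfonylhydrazide 18 (not isolated), via alkyl diazene 19 (not isolated)
Conditions: Fe(acac)3 (30 mol %), PhSiH3 (2.5 equiv), EtOH/THF, rt; then MeOH, 60 °C
Reagents that add atoms: none
Why: HAT-initiated radical cyclisation onto a sulfonylhydrazone with traceless loss of sulfinate and N2 (radical reductive alkylation of a ketone), in which the iron hydride adds a hydrogen atom to the CH2 end of the 1,1-disubstituted alkene, the tertiary radical closes the seven-membered ring on the hydrazone carbon from the only face the Z-alkene tether can reach (anti to the three-carbon bridge), and hydrazide 18 then loses p-toluenesulfinate and N2 so that C5 ends as C–H with the configuration the bridged framework imposes, while the C7 carbinol is untouched.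

Step 13
Reactants: 21 angelic acid [(2Z)-2-methylbut-2-enoic acid] (2 molecules per molecule of product)
Product: 22 bis[(2Z)-2-methylbut-2-enoyl] peroxide (diangeloyl peroxide)
Conditions: H2O2 (50 % aq., 0.55 equiv per equiv of 21), DCC (1.05 equiv per equiv of 21), CH2Cl2, −10 → 0 °C; filtered, kept and used as a titrated solution
Reagents that add atoms: hydrogen peroxide, OO; angelic acid 21 (the second molecule, which supplies the second acyl group), C/C=C(/C)C(=O)O
Why: Carbodiimide-mediated condensation of two molecules of a carboxylic acid with one of H2O2 is the standard synthesis of symmetrical diacyl peroxides (the O-acylisourea of each acid is attacked first by H2O2 and then by the peracid), and it takes place at the carboxyl carbon under neutral conditions with no nucleophilic catalyst, so the Z geometry of angelic acid is kept.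

Step 14
Reactants: 20 (7R)-7-hydroxylongipina-2,8-dien-1-one; 22 diangeloyl peroxide (1.3 equiv)
Product: 23 target, 7-hydroxy-1-oxolongipin-2-ene-8,9-diyl bis[(2Z)-2-methylbut-2-enoate] (8-O and 9-O cis; 7-OH trans to 8-O)
Conditions: OsO4 (5 mol %), 4 Å MS, CH2Cl2, 0 °C → rt, dark, no amine or water
Reagents that add atoms: none
Why: Proposed new method: osmium-catalysed syn-bis(acyloxylation) in which the diacyl peroxide is both terminal oxidant and acyl donor — OsO4 adds to the C8=C9 alkene in a concerted [3+2] fashion anti to the allylic C7 hydroxyl (Kishi-type induction, with no cationic intermediate that could trigger cyclobutylcarbinyl rearrangement) to give the hexavalent osmium glycolate, the weak O–O bond of 22 adds oxidatively to give an octavalent osmium glycolate bis(angelate) whose Os–O–C(=O)R units are mixed anhydrides of osmic and angelic acid, and two intramolecular acyl transfers to the neighbouring glycolate oxygens release the cis-8,9-diester and regenerate OsO4 with no water, base or nucleophilic catalyst present that could isomerise angelate to tiglate, the closest known chemistry being catalytic OsO4 dihydroxylation with peroxide or N-oxide reoxidants, the interception of osmate esters by boronic acids, and the syn-dioxygenation of alkenes by cyclic diacyl peroxides.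

## Compound list

1 | (2E)-3-methylpent-2-en-4-yn-1-ol | OC/C=C(\C)C#C | starting material
2 | (2E)-3-methylpent-2-en-4-ynal | O=C/C=C(\C)C#C | intermediate
3 | methyl 3-methylbut-2-enoate | COC(=O)C=C(C)C | starting material
4 | tert-butyl[(1-methoxy-3-methylbuta-1,3-dien-1-yl)oxy]dimethylsilane (isomer mixture at the ketene acetal) | COC(O[Si](C)(C)C(C)(C)C)=CC(C)=C | intermediate
5 | methyl (2E,5S,6E)-5-hydroxy-3,7-dimethylnona-2,6-dien-8-ynoate | COC(=O)/C=C(\C)C[C@H](O)/C=C(\C)C#C | intermediate
6 | methyl (2E,5S,6E)-5-[(tert-butyldimethylsilyl)oxy]-3,7-dimethylnona-2,6-dien-8-ynoate | COC(=O)/C=C(\C)C[C@H](O[Si](C)(C)C(C)(C)C)/C=C(\C)C#C | intermediate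
7 | (2E,5S,6E)-5-[(tert-butyldimethylsilyl)oxy]-3,7-dimethylnona-2,6-dien-8-ynoic acid | OC(=O)/C=C(\C)C[C@H](O[Si](C)(C)C(C)(C)C)/C=C(\C)C#C | intermediate
8 | (2E,5S,6E)-5-[(tert-butyldimethylsilyl)oxy]-3,7-dimethylnona-2,6-dien-8-ynoyl chloride | ClC(=O)/C=C(\C)C[C@H](O[Si](C)(C)C(C)(C)C)/C=C(\C)C#C | intermediate
9 | (5S,6E)-5-[(tert-butyldimethylsilyl)oxy]-7-methyl-3-methylidenenona-1,6-dien-8-yn-1-one (vinylketene) | O=C=CC(=C)C[C@H](O[Si](C)(C)C(C)(C)C)/C=C(\C)C#C | intermediate
10 | (1R,2S,5R,7R)-2-[(tert-butyldimethylsilyl)oxy]-7-ethynyl-7-methyl-4-methylidenebicyclo[3.1.1]heptan-6-one (7-methyl syn, 7-ethynyl anti to the C2–C4 bridge; silyloxy trans to C7) | O=C1[C@H]2[C@@H](O[Si](C)(C)C(C)(C)C)CC(=C)[C@@H]1[C@@]2(C)C#C | intermediate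
11 | (1R,2S,5R,7R)-7-ethynyl-2-hydroxy-7-methyl-4-methylidenebicyclo[3.1.1]heptan-6-one | O=C1[C@H]2[C@@H](O)CC(=C)[C@@H]1[C@@]2(C)C#C | intermediate
12 | (1R,5R,7R)-7-ethynyl-7-methyl-4-methylidenebicyclo[3.1.1]heptane-2,6-dione | O=C1[C@H]2C(=O)CC(=C)[C@@H]1[C@@]2(C)C#C | intermediate
13 | (1R,5R,7R)-7-ethynyl-4,7-dimethylbicyclo[3.1.1]hept-3-ene-2,6-dione | O=C1[C@H]2C(=O)C=C(C)[C@@H]1[C@@]2(C)C#C | intermediate
14 | methacrolein (2-methylprop-2-enal) | CC(=C)C=O | starting material
15 | (1R,5R,7R)-7-[(3S)-3-hydroxy-4-methylpent-4-en-1-yn-1-yl]-4,7-dimethylbicyclo[3.1.1]hept-3-ene-2,6-dione | O=C1[C@H]2C(=O)C=C(C)[C@@H]1[C@@]2(C)C#C[C@@H](O)C(C)=C | intermediate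
16 | (1R,5R,7R)-7-[(1Z,3R)-3-hydroxy-4-methylpenta-1,4-dien-1-yl]-4,7-dimethylbicyclo[3.1.1]hept-3-ene-2,6-dione | O=C1[C@H]2C(=O)C=C(C)[C@@H]1[C@@]2(C)/C=C\[C@@H](O)C(C)=C | intermediate
17 | C6 mono(4-methylbenzenesulfonyl)hydrazone of 16 (C=N geometry not defined) | Cc1ccc(cc1)S(=O)(=O)NN=C2[C@H]3C(=O)C=C(C)[C@@H]2[C@@]3(C)/C=C\[C@@H](O)C(C)=C | intermediate
18 | N'-[(7R)-7-hydroxy-1-oxolongipina-2,8-dien-5-yl]-4-methylbenzenesulfonohydrazide (N on the face syn to the enone bridge) | C1[C@@H](O)C(C)(C)[C@]2(NNS(=O)(=O)c4ccc(C)cc4)[C@H]3C(=O)C=C(C)[C@@H]2[C@@]3(C)C=1 | intermediate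
19 | (7R)-5-diazenyl-7-hydroxylongipina-2,8-dien-1-one | C1[C@@H](O)C(C)(C)[C@]2(N=N)[C@H]3C(=O)C=C(C)[C@@H]2[C@@]3(C)C=1 | intermediate
20 | (7R)-7-hydroxylongipina-2,8-dien-1-one (H5 and the C10 methyl syn to the enone bridge; 7-OH on the C4 side of the seven-membered ring) | C1[C@@H](O)C(C)(C)[C@@H]2[C@H]3C(=O)C=C(C)[C@@H]2[C@@]3(C)C=1 | intermediate
21 | angelic acid, (2Z)-2-methylbut-2-enoic acid | C/C=C(/C)C(=O)O | starting material
22 | bis[(2Z)-2-methylbut-2-enoyl] peroxide | C/C=C(/C)C(=O)OOC(=O)/C(C)=C\C | intermediate
23 | 7-hydroxy-1-oxolongipin-2-ene-8,9-diyl bis[(2Z)-2-methylbut-2-enoate] (CNP0336239.1; 8-O and 9-O cis, 7-OH trans to 8-O) | C/C=C(/C)C(=O)O[C@@H]1[C@@H](O)C(C)(C)[C@@H]2[C@H]3C(=O)C=C(C)[C@@H]2[C@@]3(C)[C@@H]1OC(=O)/C(C)=C\C | target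

## Step count and risk

Total steps: 14. Longest linear sequence: 12 steps (from 1 to 23; steps 1, 3–12 and 14; steps 2 and 13 are side branches).

The three steps most likely to fail:

Step 6 (vinylketene [2+2]). Risks are ketene dimerisation, a less nucleophilic enyne alkene and only moderate face selectivity from the silyloxy centre; if the sense of induction turns out opposite, the antipodal catalyst in step 3 corrects it. The fallback sets out from acid 7: coupling with pyrrolidine (EDC·HCl, HOBt, CH2Cl2) gives the pyrrolidine amide F1. Tf2O and 2,4,6-collidine in ClCH2CH2Cl (0 → 80 °C) convert it by the Ghosez-type keteniminium [2+2] pathway, which uses a more electrophilic and non-dimerising cumulene, into the bicyclic cyclobutaniminium triflate F2. Aqueous NaHCO3 hydrolyses this to ketone 10, where the route is rejoined.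

Step 12 (radical ring closure on the hydrazone). Risks are a slow seven-membered closure that builds two adjacent fully substituted carbons, and premature reduction of the tertiary radical. The fallback is polar and sets out from 16. MnO2 (CH2Cl2) oxidises the bis-allylic carbinol to the cross-conjugated dienone F3. [(Ph3P)CuH]6 (PhMe, −40 °C) then reduces the unhindered isopropenyl ketone in conjugate fashion, and the copper enolate closes the seven-membered ring by aldol addition to the cyclobutanone (reductive aldol cyclisation) to give the tertiary cyclobutanol ketone F4. Me4NBH(OAc)3 (MeCN/AcOH, −20 °C) reduces only the β-hydroxy ketone, by internal hydride delivery from the 5-hydroxyl, and leaves the C1 enone alone. Because the 5-hydroxyl lies in the local symmetry plane of the seven-membered ring it cannot bias the two faces of the C7 ketone, so both C7 epimers are expected: the (7R)-diol F5 is separated and carried on, and the (7S)-diol F6 is returned to F4 with MnO2. TESCl/imidazole silylates only the secondary hydroxyl of F5 to give the triethylsilyl ether F7, MeO2CCOCl/DMAP acylates the tertiary hydroxyl to give the methyl oxalate F8, and Bu3SnH/AIBN (PhMe, 110 °C) removes the tertiary oxygen by radical deoxygenation to give the deoxygenated silyl ether F9, in which the framework again forces the C5–H configuration. HF·pyridine then frees allylic alcohol 20, where the route is rejoined.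

Step 14 (the proposed osmium-catalysed bis(acyloxylation)). Risks are that the peroxide does not turn over the osmium glycolate, that acyl transfer goes to the free C7 hydroxyl, or that OsO4 attacks the angelate alkenes. The fallback uses known chemistry and sets out from 20: OsO4 (2 mol %) with NMO in acetone/water dihydroxylates C8=C9 anti to the C7 hydroxyl and gives the 7,8,9-triol F10. Angelic acid 21, pre-activated as its mixed anhydride with 2,4,6-trichlorobenzoyl chloride and Et3N (PhMe, 80 °C, no DMAP, which avoids angelate-to-tiglate isomerisation), then esterifies the cis-8,9-diol; the C7 hydroxyl next to the gem-dimethyl carbon is expected to react slowest, although C9 is also neopentylic, so this selectivity is an assumption. This gives 23.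

## Further compounds

F1 | step 6 | 1-[(2E,5S,6E)-5-[(tert-butyldimethylsilyl)oxy]-3,7-dimethylnona-2,6-dien-8-ynoyl]pyrrolidine | O=C(N1CCCC1)/C=C(\C)C[C@H](O[Si](C)(C)C(C)(C)C)/C=C(\C)C#C
F2 | step 6 | 1-[(1S,2S,5R,7R)-2-[(tert-butyldimethylsilyl)oxy]-7-ethynyl-7-methyl-4-methylidenebicyclo[3.1.1]heptan-6-ylidene]pyrrolidinium trifluoromethanesulfonate | [O-]S(=O)(=O)C(F)(F)F.C1CC[N+](C1)=C2[C@H]3[C@@H](O[Si](C)(C)C(C)(C)C)CC(=C)[C@@H]2[C@@]3(C)C#C
F3 | step 12 | (1R,5R,7R)-4,7-dimethyl-7-[(1Z)-4-methyl-3-oxopenta-1,4-dien-1-yl]bicyclo[3.1.1]hept-3-ene-2,6-dione | O=C1[C@H]2C(=O)C=C(C)[C@@H]1[C@@]2(C)/C=C\C(=O)C(C)=C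
F4 | step 12 | 5-hydroxylongipina-2,8-diene-1,7-dione (5-OH syn to the enone bridge) | C1C(=O)C(C)(C)[C@]2(O)[C@H]3C(=O)C=C(C)[C@@H]2[C@@]3(C)C=1
F5 | step 12 | (7R)-5,7-dihydroxylongipina-2,8-dien-1-one (5-OH syn to the enone bridge) | C1[C@@H](O)C(C)(C)[C@]2(O)[C@H]3C(=O)C=C(C)[C@@H]2[C@@]3(C)C=1
F6 | step 12 | (7S)-5,7-dihydroxylongipina-2,8-dien-1-one (C7 epimer of F5) | C1[C@H](O)C(C)(C)[C@]2(O)[C@H]3C(=O)C=C(C)[C@@H]2[C@@]3(C)C=1
F7 | step 12 | (7R)-5-hydroxy-7-[(triethylsilyl)oxy]longipina-2,8-dien-1-one | C1[C@@H](O[Si](CC)(CC)CC)C(C)(C)[C@]2(O)[C@H]3C(=O)C=C(C)[C@@H]2[C@@]3(C)C=1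
F8 | step 12 | methyl (7R)-1-oxo-7-[(triethylsilyl)oxy]longipina-2,8-dien-5-yl oxalate | C1[C@@H](O[Si](CC)(CC)CC)C(C)(C)[C@]2(OC(=O)C(=O)OC)[C@H]3C(=O)C=C(C)[C@@H]2[C@@]3(C)C=1
F9 | step 12 | (7R)-7-[(triethylsilyl)oxy]longipina-2,8-dien-1-one | C1[C@@H](O[Si](CC)(CC)CC)C(C)(C)[C@@H]2[C@H]3C(=O)C=C(C)[C@@H]2[C@@]3(C)C=1
F10 | step 14 | 7,8,9-trihydroxylongipin-2-en-1-one (8-OH and 9-OH cis; 7-OH trans to 8-OH) | O[C@@H]1[C@@H](O)C(C)(C)[C@@H]2[C@H]3C(=O)C=C(C)[C@@H]2[C@@]3(C)[C@@H]1O
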